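The decalin is disconnected at the ring-fusion bond C5–C10 and at C8–C9 (drimane numbering), the two bonds of ring B that an intramolecular Diels–Alder reaction makes together. The precursor is an open-chain trienal: an (E)-2-alkyl-4-arylbut-2-enal (formyl on C10 as latent angular methyl, ArCH2 on C9) joined through C1–C4 to a vinylallene (C5=C6–C7=C8=C12). One catalytic, enantioselective cycloaddition closes ring B and, through the tether, ring A, and sets C5, C9 and C10: the quaternary fusion carbon C10 is the dienophile carbon that carries the activating group. The resulting 6,8(12)-diene is later reduced 1,4 to the C7=C8 alkene.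

Key step: step 12

Remarks on the chemistry:
- Atoms are numbered as in drimane: ring A = C1–C5 and C10, ring B = C5–C10, C11 = benzylic CH2 on C9, C12 = carbon on C8, C15 = carbon on C10. β is the face of the C10 substituent.
- The target has a trans ring fusion (5α-H, 10β-CH3) with 9β-H, so the ArCH2 group on C9 is α (anti to the angular methyl).
- SEM = 2-(trimethylsilyl)ethoxymethyl; SEMO = SEM-oxy.
- Assumption: the two aryl hydrogen sulfates at the end of the route are drawn as free acids, as in the target SMILES. In practice they are handled as sodium or tetrabutylammonium salts, and the free acid is liberated by cold cation exchange.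

Step 1
Reactants: 1 isobutyronitrile; 2 6-bromohex-1-ene
Product: 3 2,2-dimethyloct-7-enenitrile
Conditions: LiN(i-Pr)2, THF, −78 °C; then 2, −78 °C to rt
Reagents that add atoms: none
Why: SN2 alkylation of the lithiated nitrile with a primary bromide builds the quaternary carbon C4 with its two methyl groups; no stereocentre is involved.

Step 2
Reactants: 3 2,2-dimethyloct-7-enenitrile
Product: 5 2,2-dimethyloct-7-enal, via aldimine 4 (not isolated)
Conditions: i-Bu2AlH, CH2Cl2, −78 °C; then 1 M HCl, 0 °C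
Reagents that add atoms: water, O
Why: Partial reduction of the hindered tertiary nitrile stops at the N-aluminated aldimine, which is hydrolysed to the aldehyde on acidic work-up; the terminal alkene is inert.

Step 3
Reactants: 5 2,2-dimethyloct-7-enal
Product: 6 (1E)-1-iodo-3,3-dimethylnona-1,8-diene
Conditions: CrCl2 (6 equiv), CHI3 (2 equiv), THF, 0 °C to rt
Reagents that add atoms: iodoform, IC(I)I
Why: Takai olefination, in which the geminal dichromium species from CHI3 adds to the aldehyde and eliminates to the (E)-iodoalkene; this fixes the (E)-C5=C6 geometry of the later diene and leaves the remote terminal alkene alone.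

Step 4
Reactants: 6 (1E)-1-iodo-3,3-dimethylnona-1,8-diene
Product: 8 (7E)-8-iodo-6,6-dimethyloct-7-enal, via diol 7 (not isolated)
Conditions: OsO4 (2 mol%), NaIO4 (4 equiv), 2,6-lutidine, 1,4-dioxane/H2O 3:1, rt
Reagents that add atoms: sodium periodate (terminal oxidant and oxygen source), [Na+].[O-]I(=O)(=O)=O; osmium tetroxide (catalytic oxygen-transfer agent), O=[Os](=O)(=O)=O
Why: Lemieux–Johnson oxidation, in which OsO4 dihydroxylates the electron-rich monosubstituted alkene much faster than the hindered, electron-poor iodoalkene and periodate cleaves the diol to the aldehyde.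

Step 5
Reactants: 8 (7E)-8-iodo-6,6-dimethyloct-7-enal
Product: 9 (7E)-8-iodo-6,6-dimethyl-2-methylideneoct-7-enal
Conditions: 37% aq. CH2O, pyrrolidine (10 mol%), propanoic acid (10 mol%), i-PrOH, 45 °C
Reagents that add atoms: formaldehyde, C=O
Why: Amine-catalysed Mannich condensation with formaldehyde followed by elimination (α-methylenation of an α-unbranched aldehyde) gives the 2-substituted acrolein, whose CH2 carbon is a placeholder that the metathesis in step 10 replaces by C9; the iodoalkene is untouched.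

Step 6
Reactants: 10 2,4,5-trihydroxybenzaldehyde
Product: 11 2,4,5-tris(SEMO)benzaldehyde
Conditions: SEMCl (4 equiv), i-Pr2NEt (6 equiv), DMF, 0 to 40 °C, argon
Reagents that add atoms: 2-(trimethylsilyl)ethoxymethyl chloride, C[Si](C)(C)CCOCCl
Why: O-Alkylation of the three phenols; SEM is chosen because it directs ortho-lithiation, survives dissolving metal and is removed by fluoride after the sulfate is in place.

Step 7
Reactants: 11 2,4,5-tris(SEMO)benzaldehyde
Product: 13 2,4,5-tris(SEMO)phenol, via aryl formate 12 (not isolated)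
Conditions: mCPBA, NaHCO3, CH2Cl2, 0 °C to rt; then K2CO3 (cat.), MeOH, rt
Reagents that add atoms: 3-chloroperoxybenzoic acid, OOC(=O)c1cccc(Cl)c1
Why: Baeyer–Villiger (Dakin-type) oxidation of the electron-rich benzaldehyde with aryl migration gives the formate, which mild methanolysis cleaves to the phenol; this singles out the oxygen that will carry the sulfate.

Step 8
Reactants: 13 2,4,5-tris(SEMO)phenol
Product: 14 1-(benzyloxy)-2,4,5-tris(SEMO)benzene
Conditions: BnBr, K2CO3, DMF, rt
Reagents that add atoms: benzyl bromide, BrCc1ccccc1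
Why: O-Benzylation gives this one oxygen a protecting group that the Li/NH3 step removes while the SEM ethers stay.

Step 9
Reactants: 14 1-(benzyloxy)-2,4,5-tris(SEMO)benzene; 15 allyl bromide
Product: 17 1-(benzyloxy)-3-(prop-2-en-1-yl)-2,4,5-tris(SEMO)benzene, via aryllithium 16 (not isolated)
Conditions: n-BuLi, THF, 0 °C, 1 h; then CuI (5 mol%), 15, −78 °C to rt
Reagents that add atoms: none
Why: Directed ortho-metalation should take place at the only ring position flanked by two SEMO groups (cooperative coordination, faster than at the position between OSEM and OBn), and allylation of the aryllithium then places the benzyloxy group meta to the new carbon substituent.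

Step 10
Reactants: 9 (7E)-8-iodo-6,6-dimethyl-2-methylideneoct-7-enal; 17 1-(benzyloxy)-3-(prop-2-en-1-yl)-2,4,5-tris(SEMO)benzene
Product: 18 (2E,7E)-2-{2-[3-(benzyloxy)-2,5,6-tris(SEMO)phenyl]ethylidene}-8-iodo-6,6-dimethyloct-7-enal
Conditions: second-generation Hoveyda–Grubbs catalyst, (H2IMes)Cl2Ru=CH(C6H4-2-O-i-Pr) (5 mol%), 1,4-benzoquinone (10 mol%), 17 (2 equiv), CH2Cl2, 40 °C
Reagents that add atoms: none
Why: Olefin cross-metathesis of a terminal alkene with a 2-substituted acrolein is a selective pairing and gives the thermodynamically preferred (E)-trisubstituted enal (ArCH2 trans to CHO), the geometry that later becomes the C9 configuration; the hindered iodoalkene is a spectator.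

Step 11
Reactants: 18 (2E,7E)-2-{2-[3-(benzyloxy)-2,5,6-tris(SEMO)phenyl]ethylidene}-8-iodo-6,6-dimethyloct-7-enal; 19 tributyl(propa-1,2-dien-1-yl)stannane
Product: 20 (2E,7E)-2-{2-[3-(benzyloxy)-2,5,6-tris(SEMO)phenyl]ethylidene}-6,6-dimethylundeca-7,9,10-trienal
Conditions: Pd2(dba)3 (2.5 mol%), AsPh3 (20 mol%), CuI (10 mol%), DMF, rt, dark; product kept cold and used at once
Reagents that add atoms: none
Why: Stille coupling of the (E)-alkenyl iodide with the allenylstannane proceeds with retention and gives the (E)-vinylallene; the enal is tolerated under these neutral conditions.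

Step 12
Reactants: 20 (2E,7E)-2-{2-[3-(benzyloxy)-2,5,6-tris(SEMO)phenyl]ethylidene}-6,6-dimethylundeca-7,9,10-trienal
Product: 21 (1R,4aS,8aS)-1-{[3-(benzyloxy)-2,5,6-tris(SEMO)phenyl]methyl}-5,5-dimethyl-2-methylidene-1,2,4a,5,6,7,8,8a-octahydronaphthalene-8a-carbaldehyde (trans-fused; 10β-CHO, 5α-H, 9β-H, 9α-CH2Ar)
Conditions: (S)-1-(2-methylphenyl)-3,3-diphenyltetrahydro-1H,3H-pyrrolo[1,2-c][1,3,2]oxazaborole (20 mol%), Tf2NH (18 mol%), CH2Cl2, −78 to −20 °C
Reagents that add atoms: none
Why: The boron cation binds the formyl oxygen of the (E)-2-alkylenal and lowers its LUMO, so that a concerted, asynchronous normal-demand [4+2] cycloaddition with the tethered vinylallene follows, in which the unhindered C8–C9 bond (allene central carbon to the enal β-carbon) runs ahead of the congested C5–C10 bond. The closest known reaction type is the oxazaborolidinium-catalysed enantioselective intramolecular Diels–Alder reaction of 2-substituted trienals, combined with the known high diene reactivity of vinylallenes, whose s-cis form carries no inside substituent. Ring B closes as the six-membered cycloaddition ring (C5–C6–C7–C8 plus C9–C10) and ring A closes in the same event as the tether ring (C10–C1–C2–C3–C4–C5) when the C5–C10 bond forms. C9 relative to C10 is fixed by suprafacial addition to the (E)-alkene (H9 cis to the formyl group, CH2Ar trans), C5 relative to C10 by the formyl-endo, tether-exo transition state (trans fusion, H5 anti to the formyl group), and the absolute configuration by the catalyst, whose aryl groups shield one face of the bound enal. The step needs endo over exo selectivity and one enantiotopic face: because the activating group sits on the tether-bearing dienophile carbon, the Lewis-acid-enforced endo mode and the trans ring fusion coincide, and the gem-dimethyl group at C4 favours the folded reactive conformer. The sense of induction is to be confirmed on the first run, the antipodal catalyst being equally accessible.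

Step 13
Reactants: 21 the cycloadduct aldehyde
Product: 23 1-(benzyloxy)-3-{[(1R,4aS,8aR)-5,5,8a-trimethyl-2-methylidene-1,2,4a,5,6,7,8,8a-octahydronaphthalen-1-yl]methyl}-2,4,5-tris(SEMO)benzene, via tosylhydrazone 22 (not isolated)
Conditions: TsNHNH2, THF, 50 °C; then catecholborane, CHCl3, 0 °C; NaOAc·3H2O, 60 °C
Reagents that add atoms: none
Why: Caglioti-type reduction, in which the non-conjugated tosylhydrazone is reduced at C=N by catecholborane and acetate-induced loss of sulfinate and N2 leaves the C10 methyl group under near-neutral conditions that spare the diene, the acetals and C9 (the 8a descriptor changes only through the priority rules).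

Step 14
Reactants: 23 the benzyl-protected 6,8(12)-diene
Product: 24 3-{[(1R,4aS,8aS)-2,5,5,8a-tetramethyl-1,4,4a,5,6,7,8,8a-octahydronaphthalen-1-yl]methyl}-2,4,5-tris(SEMO)phenol
Conditions: Li (8 equiv), NH3(l)/THF, t-BuOH (2 equiv), −78 °C; then solid NH4Cl
Reagents that add atoms: none
Why: Birch-type dissolving-metal 1,4-reduction of the s-trans diene (radical anion protonated at C12, allyl anion at the less substituted C6, as in the reduction of abietic acid) should give the trisubstituted C7=C8 alkene with its C12 methyl group, and the same conditions cleave the benzyl ether; no stereocentre is formed or epimerised.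

Step 15
Reactants: 24 the phenol
Product: 25 2,4,5-tris(SEMO)-3-{[(1R,4aS,8aS)-2,5,5,8a-tetramethyl-1,4,4a,5,6,7,8,8a-octahydronaphthalen-1-yl]methyl}phenyl hydrogen sulfate
Conditions: SO3·pyridine (5 equiv), pyridine, 50 °C; then aq. NaHCO3
Reagents that add atoms: sulfur trioxide–pyridine complex, [O-]S(=O)(=O)[n+]1ccccc1
Why: O-Sulfonation of the single free phenol; the three other oxygens are blocked, so the position of the sulfate is unambiguous.

Step 16
Reactants: 25 the tris-SEM aryl sulfate
Product: 26 2,4,5-trihydroxy-3-{[(1R,4aS,8aS)-2,5,5,8a-tetramethyl-1,4,4a,5,6,7,8,8a-octahydronaphthalen-1-yl]methyl}phenyl hydrogen sulfate (CNP0445131.2)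
Conditions: Bu4NF (12 equiv), ethylenediamine (6 equiv), THF/DMPU, 70 °C, argon; then aq. NH4Cl with sodium ascorbate; reversed-phase chromatography; cold H+-form cation exchange
Reagents that add atoms: none
Why: Fluoride attacks silicon and each SEM group fragments to fluorotrimethylsilane, ethene and formaldehyde (trapped by ethylenediamine) under basic, non-acidic conditions that the aryl sulfate monoester and the C7=C8 alkene tolerate.

Compound list
1 | isobutyronitrile | CC(C)C#N | starting material
2 | 6-bromohex-1-ene | C=CCCCCBr | starting material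
3 | 2,2-dimethyloct-7-enenitrile | C=CCCCCC(C)(C)C#N | intermediate
4 | 2,2-dimethyloct-7-en-1-imine (formed as its N-aluminium derivative) | C=CCCCCC(C)(C)C=N | intermediate
5 | 2,2-dimethyloct-7-enal | C=CCCCCC(C)(C)C=O | intermediate
6 | (1E)-1-iodo-3,3-dimethylnona-1,8-diene | C=CCCCCC(C)(C)/C=C/I | intermediate
7 | (8E)-9-iodo-7,7-dimethylnon-8-ene-1,2-diol (racemic) | OCC(O)CCCCC(C)(C)/C=C/I | intermediate
8 | (7E)-8-iodo-6,6-dimethyloct-7-enal | O=CCCCCC(C)(C)/C=C/I | intermediate
9 | (7E)-8-iodo-6,6-dimethyl-2-methylideneoct-7-enal | C=C(C=O)CCCC(C)(C)/C=C/I | intermediate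
10 | 2,4,5-trihydroxybenzaldehyde | O=Cc1cc(O)c(O)cc1O | starting material
11 | 2,4,5-tris{[2-(trimethylsilyl)ethoxy]methoxy}benzaldehyde | O=Cc1cc(OCOCC[Si](C)(C)C)c(OCOCC[Si](C)(C)C)cc1OCOCC[Si](C)(C)C | intermediate
12 | 2,4,5-tris{[2-(trimethylsilyl)ethoxy]methoxy}phenyl formate | O=COc1cc(OCOCC[Si](C)(C)C)c(OCOCC[Si](C)(C)C)cc1OCOCC[Si](C)(C)C | intermediate
13 | 2,4,5-tris{[2-(trimethylsilyl)ethoxy]methoxy}phenol | Oc1cc(OCOCC[Si](C)(C)C)c(OCOCC[Si](C)(C)C)cc1OCOCC[Si](C)(C)C | intermediate
14 | 1-(benzyloxy)-2,4,5-tris{[2-(trimethylsilyl)ethoxy]methoxy}benzene | C(Oc1cc(OCOCC[Si](C)(C)C)c(OCOCC[Si](C)(C)C)cc1OCOCC[Si](C)(C)C)c1ccccc1 | intermediate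
15 | allyl bromide (3-bromoprop-1-ene) | C=CCBr | starting material
16 | [3-(benzyloxy)-2,5,6-tris(SEMO)phenyl]lithium | [Li]c1c(OCOCC[Si](C)(C)C)c(OCOCC[Si](C)(C)C)cc(OCc2ccccc2)c1OCOCC[Si](C)(C)C | intermediate
17 | 1-(benzyloxy)-3-(prop-2-en-1-yl)-2,4,5-tris(SEMO)benzene | C=CCc1c(OCOCC[Si](C)(C)C)c(OCOCC[Si](C)(C)C)cc(OCc2ccccc2)c1OCOCC[Si](C)(C)C | intermediate
18 | (2E,7E)-2-{2-[3-(benzyloxy)-2,5,6-tris(SEMO)phenyl]ethylidene}-8-iodo-6,6-dimethyloct-7-enal | O=C/C(=C/Cc1c(OCOCC[Si](C)(C)C)c(OCOCC[Si](C)(C)C)cc(OCc2ccccc2)c1OCOCC[Si](C)(C)C)CCCC(C)(C)/C=C/I | intermediate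
19 | tributyl(propa-1,2-dien-1-yl)stannane | C=C=C[Sn](CCCC)(CCCC)CCCC | starting material
20 | (2E,7E)-2-{2-[3-(benzyloxy)-2,5,6-tris(SEMO)phenyl]ethylidene}-6,6-dimethylundeca-7,9,10-trienal | O=C/C(=C/Cc1c(OCOCC[Si](C)(C)C)c(OCOCC[Si](C)(C)C)cc(OCc2ccccc2)c1OCOCC[Si](C)(C)C)CCCC(C)(C)/C=C/C=C=C | intermediate
21 | (1R,4aS,8aS)-1-{[3-(benzyloxy)-2,5,6-tris(SEMO)phenyl]methyl}-5,5-dimethyl-2-methylidene-1,2,4a,5,6,7,8,8a-octahydronaphthalene-8a-carbaldehyde | C=C1C=C[C@H]2C(C)(C)CCC[C@]2(C=O)[C@@H]1Cc1c(OCOCC[Si](C)(C)C)c(OCOCC[Si](C)(C)C)cc(OCc3ccccc3)c1OCOCC[Si](C)(C)C | intermediate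
22 | N-tosylhydrazone of 21 | C=C1C=C[C@H]2C(C)(C)CCC[C@]2(C=NNS(=O)(=O)c3ccc(C)cc3)[C@@H]1Cc1c(OCOCC[Si](C)(C)C)c(OCOCC[Si](C)(C)C)cc(OCc3ccccc3)c1OCOCC[Si](C)(C)C | intermediate
23 | 1-(benzyloxy)-3-{[(1R,4aS,8aR)-5,5,8a-trimethyl-2-methylidene-1,2,4a,5,6,7,8,8a-octahydronaphthalen-1-yl]methyl}-2,4,5-tris(SEMO)benzene | C=C1C=C[C@H]2C(C)(C)CCC[C@]2(C)[C@@H]1Cc1c(OCOCC[Si](C)(C)C)c(OCOCC[Si](C)(C)C)cc(OCc3ccccc3)c1OCOCC[Si](C)(C)C | intermediate
24 | 3-{[(1R,4aS,8aS)-2,5,5,8a-tetramethyl-1,4,4a,5,6,7,8,8a-octahydronaphthalen-1-yl]methyl}-2,4,5-tris(SEMO)phenol | CC1=CC[C@H]2C(C)(C)CCC[C@]2(C)[C@@H]1Cc1c(OCOCC[Si](C)(C)C)c(OCOCC[Si](C)(C)C)cc(O)c1OCOCC[Si](C)(C)C | intermediate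
25 | 2,4,5-tris(SEMO)-3-{[(1R,4aS,8aS)-2,5,5,8a-tetramethyl-1,4,4a,5,6,7,8,8a-octahydronaphthalen-1-yl]methyl}phenyl hydrogen sulfate | CC1=CC[C@H]2C(C)(C)CCC[C@]2(C)[C@@H]1Cc1c(OCOCC[Si](C)(C)C)c(OCOCC[Si](C)(C)C)cc(OS(=O)(=O)O)c1OCOCC[Si](C)(C)C | intermediate
26 | 2,4,5-trihydroxy-3-{[(1R,4aS,8aS)-2,5,5,8a-tetramethyl-1,4,4a,5,6,7,8,8a-octahydronaphthalen-1-yl]methyl}phenyl hydrogen sulfate | CC1=CC[C@H]2C(C)(C)CCC[C@]2(C)[C@@H]1Cc1c(O)c(O)cc(OS(=O)(=O)O)c1O | target

Total step count: 16. Longest linear sequence: 12 steps (steps 1–5 and 10–16); the arene branch (steps 6–9) joins at step 10.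

Steps most likely to fail

Step 12. The ether oxygens of the arene (three acetals and a benzyl ether) may compete with the formyl group for the boron cation, so that turnover stalls and a weakly controlled background cycloaddition erodes facial and endo selectivity. The C5–C10 bond must also form between two congested carbons. The fallback cyclises before the arene is attached; it sets out from 8 and comes back at 24. Aldehyde 8 is condensed with ethyl glyoxylate (pyrrolidine, AcOH cat., toluene; amine-catalysed aldol condensation) to ethyl (2E,8E)-3-formyl-9-iodo-7,7-dimethylnona-2,8-dienoate F1. Stille coupling with 19 as in step 11 gives ethyl (2E,8E)-3-formyl-7,7-dimethyldodeca-2,8,10,11-tetraenoate F2. The same oxazaborolidinium-catalysed cycloaddition, now on a doubly activated dienophile free of Lewis-basic ethers, should give the formyl ester F3 (formyl endo and ester exo, hence trans fusion and a 9α-ester). The formyl group is reduced as in step 13 through the tosylhydrazone F4 to the 10-methyl ester F5. i-Bu2AlH at −78 °C gives the 9α-carbaldehyde F6, and aryllithium 16 adds to it to give the benzylic carbinol F7 (either C11 epimer). Li/NH3 then NH4Cl removes the benzylic hydroxyl, reduces the diene 1,4 and cleaves the benzyl ether in one operation to give 24.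

Step 14. The allyl anion may be protonated at C8 instead of C6 (giving the 1,2-reduced alkene), the electron-rich arene may be over-reduced, or SEM groups may be partly lost. The fallback replaces the electron-transfer reduction by an ionic sequence through a vinyl epoxide; it sets out from 23 and comes back at 24. mCPBA/NaHCO3 at −20 °C epoxidises the more exposed exocyclic 8(12)-alkene to the spiro-epoxide F8. i-Bu2AlH opens the vinyl epoxide by SN2′ hydride delivery at C6 to give the primary allylic alcohol F9, which already has the C7=C8 alkene. MsCl/Et3N gives the mesylate F10, and LiBHEt3 displaces it directly (SN2) to give the benzyl ether F11. Lithium naphthalenide (LiC10H8, THF, −25 °C) removes the benzyl group without touching the isolated alkene to give 24.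

Step 16. Fluoride fragmentation of the two hindered inner SEM groups may stay incomplete, released formaldehyde may hydroxymethylate the electron-rich ring, and the polyphenolate may be oxidised by air to a quinone. The fallback masks the sulfate so that the acetals can be removed with a Lewis acid and the sulfate is unveiled last under neutral reducing conditions; it sets out from 24 and comes back at 26. 2,2,2-Trichloroethyl chlorosulfate with Et3N and DMAP gives the aryl trichloroethyl sulfate F12. MgBr2·OEt2 in Et2O/MeNO2 removes the three SEM groups to give the triol F13. Zn dust with HCO2NH4 in MeOH at rt cleaves the trichloroethyl group reductively to give 26.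

Further compounds
F1 | step 12 | ethyl (2E,8E)-3-formyl-9-iodo-7,7-dimethylnona-2,8-dienoate | CCOC(=O)/C=C(/C=O)CCCC(C)(C)/C=C/I
F2 | step 12 | ethyl (2E,8E)-3-formyl-7,7-dimethyldodeca-2,8,10,11-tetraenoate | CCOC(=O)/C=C(/C=O)CCCC(C)(C)/C=C/C=C=C
F3 | step 12 | ethyl 8a-formyl-5,5-dimethyl-2-methylidene-1,2,4a,5,6,7,8,8a-octahydronaphthalene-1-carboxylate, configured as 21 (10β-CHO, 5α-H, 9α-CO2Et) | C=C1C=C[C@H]2C(C)(C)CCC[C@]2(C=O)[C@@H]1C(=O)OCC
F4 | step 12 | N-tosylhydrazone of F3 | C=C1C=C[C@H]2C(C)(C)CCC[C@]2(C=NNS(=O)(=O)c3ccc(C)cc3)[C@@H]1C(=O)OCC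
F5 | step 12 | ethyl 5,5,8a-trimethyl-2-methylidene-1,2,4a,5,6,7,8,8a-octahydronaphthalene-1-carboxylate (10β-CH3, 5α-H, 9α-CO2Et) | C=C1C=C[C@H]2C(C)(C)CCC[C@]2(C)[C@@H]1C(=O)OCC
F6 | step 12 | 5,5,8a-trimethyl-2-methylidene-1,2,4a,5,6,7,8,8a-octahydronaphthalene-1-carbaldehyde (9α-CHO) | C=C1C=C[C@H]2C(C)(C)CCC[C@]2(C)[C@@H]1C=O
F7 | step 12 | [3-(benzyloxy)-2,5,6-tris(SEMO)phenyl][5,5,8a-trimethyl-2-methylidene-1,2,4a,5,6,7,8,8a-octahydronaphthalen-1-yl]methanol (either C11 epimer) | C=C1C=C[C@H]2C(C)(C)CCC[C@]2(C)[C@@H]1C(O)c1c(OCOCC[Si](C)(C)C)c(OCOCC[Si](C)(C)C)cc(OCc3ccccc3)c1OCOCC[Si](C)(C)C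
F8 | step 14 | 8,12-epoxide of 23 (spiro-oxirane at C8, either C8 epimer) | O1CC12C=C[C@H]3C(C)(C)CCC[C@]3(C)[C@@H]2Cc1c(OCOCC[Si](C)(C)C)c(OCOCC[Si](C)(C)C)cc(OCc4ccccc4)c1OCOCC[Si](C)(C)C
F9 | step 14 | 12-hydroxy derivative of F11 (C7=C8 alkene, CH2OH on C8) | OCC1=CC[C@H]2C(C)(C)CCC[C@]2(C)[C@@H]1Cc1c(OCOCC[Si](C)(C)C)c(OCOCC[Si](C)(C)C)cc(OCc3ccccc3)c1OCOCC[Si](C)(C)C
F10 | step 14 | methanesulfonate of F9 | CS(=O)(=O)OCC1=CC[C@H]2C(C)(C)CCC[C@]2(C)[C@@H]1Cc1c(OCOCC[Si](C)(C)C)c(OCOCC[Si](C)(C)C)cc(OCc3ccccc3)c1OCOCC[Si](C)(C)C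
F11 | step 14 | benzyl ether of 24 | CC1=CC[C@H]2C(C)(C)CCC[C@]2(C)[C@@H]1Cc1c(OCOCC[Si](C)(C)C)c(OCOCC[Si](C)(C)C)cc(OCc3ccccc3)c1OCOCC[Si](C)(C)C
F12 | step 16 | 2,2,2-trichloroethyl sulfate diester of 24 | CC1=CC[C@H]2C(C)(C)CCC[C@]2(C)[C@@H]1Cc1c(OCOCC[Si](C)(C)C)c(OCOCC[Si](C)(C)C)cc(OS(=O)(=O)OCC(Cl)(Cl)Cl)c1OCOCC[Si](C)(C)C
F13 | step 16 | 2,2,2-trichloroethyl sulfate diester of 26 | CC1=CC[C@H]2C(C)(C)CCC[C@]2(C)[C@@H]1Cc1c(O)c(O)cc(OS(=O)(=O)OCC(Cl)(Cl)Cl)c1O
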